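The carbocycle (C1'–C6'; C1' is the carbinol carbon on C2 of the dihydrobenzofuran) is disconnected across C3'–C4'. Its trans-diaxial C3'–OH/C4'–OMe pair, with C3'–OH cis to the tertiary C1'–OH, is the retron of a hydroxyl-directed epoxidation and trans-diaxial methanolysis of a cyclohex-3-en-1-ol. That cyclohexene is closed last, in one operation, by ring-closing metathesis, which forms C3'=C4' from an allyl and a but-3-enyl arm on C1'. The precursor is a tertiary alcohol from chelation-controlled allylation of a trans-2-(pent-4-enoyl)-2,3-dihydrobenzofuran, built from dihydroconiferyl alcohol and furan-2(5H)-one by rhodium-catalysed asymmetric conjugate arylation and a lactone-templated closure of the oxygen ring.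

Key step: step 9

Remark: dihydrobenzofuran atoms are O1, C2, C3, C3a–C7a; cyclohexane atoms are C1'–C6' (C3' = CHOH, C4' = CHOMe); TBS = tert-butyldimethylsilyl.
Remark: lactol 15 (and its magnesium salt 14) is taken as both hemiketal epimers in equilibrium with the open hydroxy ketone; the hemiketal centre is lost in step 7, so it carries no descriptor.

Step 1
Reactants: 1 dihydroconiferyl alcohol [4-(3-hydroxypropyl)-2-methoxyphenol]
Product: 2 2-bromo-4-(3-hydroxypropyl)-6-methoxyphenol
Conditions: NBS, i-Pr2NH (cat.), CH2Cl2, 0 °C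
Reagents that add atoms: N-bromosuccinimide, O=C1CCC(=O)N1Br
Why: Electrophilic aromatic bromination of a para-blocked phenol (amine-catalysed ortho-bromination with NBS) should go to the one free position ortho to the hydroxyl, the carbon that later becomes C3a, while the primary alcohol is inert.

Step 2
Reactants: 2 2-bromo-4-(3-hydroxypropyl)-6-methoxyphenol
Product: 3 1-bromo-2-(TBS-oxy)-3-methoxy-5-[3-(TBS-oxy)propyl]benzene
Conditions: TBSCl (2.4 equiv), imidazole, DMF, rt
Reagents that add atoms: tert-butyldimethylsilyl chloride, CC(C)(C)[Si](C)(C)Cl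
Why: Silyl ether formation (TBSCl/imidazole) caps the phenol and the primary alcohol before lithiation and leaves the phenol as an aryl silyl ether that fluoride can later remove selectively.

Step 3
Reactants: 3 1-bromo-2-(TBS-oxy)-3-methoxy-5-[3-(TBS-oxy)propyl]benzene
Product: 6 {2-(TBS-oxy)-3-methoxy-5-[3-(TBS-oxy)propyl]phenyl}boronic acid, via aryllithium 4 (not isolated), via lithium aryltriisopropoxyborate 5 (not isolated)
Conditions: B(OiPr)3, n-BuLi, THF/toluene, −78 °C; then sat. aq. NH4Cl, 0 °C
Reagents that add atoms: triisopropyl borate, CC(C)OB(OC(C)C)OC(C)C; water, O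
Why: Bromine–lithium exchange under in situ quench (lithiation–borylation) should trap the aryllithium with the borate as it forms, before the ortho silyl group can migrate from oxygen to carbon, and mild hydrolysis of the borate releases the boronic acid.

Step 4
Reactants: 6 {2-(TBS-oxy)-3-methoxy-5-[3-(TBS-oxy)propyl]phenyl}boronic acid; 7 furan-2(5H)-one
Product: 8 (4R)-4-{2-(TBS-oxy)-3-methoxy-5-[3-(TBS-oxy)propyl]phenyl}oxolan-2-one
Conditions: [Rh(OH)((R)-BINAP)]2 (3 mol %), 7 (2 equiv), dioxane/H2O 10:1, 50 °C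
Reagents that add atoms: none
Why: Hayashi–Miyaura rhodium-catalysed asymmetric 1,4-addition, in which the aryl group passes from boron to the hydroxorhodium–BINAP complex, adds across the butenolide C=C and the rhodium enolate is hydrolysed, the (R)-BINAP pocket exposing the face that leads to the (4R)-lactone, whose stereocentre becomes C3 (R) of the dihydrobenzofuran.

Step 5
Reactants: 8 (4R)-4-aryl-oxolan-2-one
Product: 12 cis-fused tricyclic lactone [γ-lactone between the 2-carboxyl and the 3-hydroxymethyl group of (2R,3R)-3-(hydroxymethyl)-7-methoxy-5-[3-(TBS-oxy)propyl]-2,3-dihydro-1-benzofuran-2-carboxylic acid], via lithium enolate 9 (not isolated), via iodolactone 10 (not isolated), via phenoxide 11 (not isolated)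
Conditions: LiN(SiMe3)2, THF, −78 °C; I2, −78 °C; then Bu4NF (1.05 equiv), −78 → 0 °C
Reagents that add atoms: none
Why: Enolate iodination followed by an intramolecular Williamson etherification, in which iodine enters the lactone α-carbon anti to the aryl group, fluoride cleaves the labile aryl silyl ether, and the phenoxide displaces iodide in a 5-exo-tet SN2 reaction with inversion, so the new centre (C2) is fixed cis to C3 by the five-five ring fusion and any cis iodide is recycled by iodide exchange.

Step 6
Reactants: 12 cis-fused tricyclic lactone; 13 but-3-enylmagnesium bromide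
Product: 15 cis-fused lactol [cyclic hemiketal between the 3-hydroxymethyl group and the carbonyl of the (2R,3R)-2-(pent-4-enoyl)dihydrobenzofuran], via bromomagnesium hemiketalate 14 (not isolated)
Conditions: 13 (1.2 equiv), THF, −78 °C; sat. aq. NH4Cl
Reagents that add atoms: none
Why: Mono-addition of a Grignard reagent to a γ-lactone should stop after one but-3-enyl group because the tetrahedral magnesium hemiketalate is stable at −78 °C and frees the carbonyl group only on work-up, where the product rests as the cis-fused lactol.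

Step 7
Reactants: 15 cis-fused lactol
Product: 17 1-{(2S,3R)-3-(TBS-oxymethyl)-7-methoxy-5-[3-(TBS-oxy)propyl]-2,3-dihydro-1-benzofuran-2-yl}pent-4-en-1-one, via cis ketone 16 (not isolated)
Conditions: TBSCl, imidazole, DMF, rt; then DBU, 40 °C
Reagents that add atoms: tert-butyldimethylsilyl chloride, CC(C)(C)[Si](C)(C)Cl
Why: Ring–chain tautomerism of the lactol exposes the primary alcohol for silylation, and DBU then equilibrates the α-aryloxy ketone centre C2 through its enol (thermodynamic epimerisation) from the cis (2R,3R) to the more stable trans (2S,3R) arrangement, while the non-acidic C3 is untouched.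

Step 8
Reactants: 17 trans (2S,3R) pent-4-enoyl ketone; 18 allylmagnesium bromide
Product: 20 (4S)-4-{(2S,3R)-3-(TBS-oxymethyl)-7-methoxy-5-[3-(TBS-oxy)propyl]-2,3-dihydro-1-benzofuran-2-yl}octa-1,7-dien-4-ol, via bromomagnesium alkoxide 19 (not isolated)
Conditions: MgBr2·OEt2 (3 equiv), CH2Cl2, −78 °C; then 18 (Et2O), −78 °C; sat. aq. NH4Cl
Reagents that add atoms: none
Why: Cram-chelate-controlled Grignard addition, in which magnesium bridges the ketone oxygen and ring oxygen O1 (helped by the neighbouring 7-methoxy group) and holds C=O syn to O1, so the allyl group attacks from the side of C2–H, away from C3, and gives the (4S) carbinol, the future (1'S) centre.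

Step 9
Reactants: 20 (4S)-octa-1,7-dien-4-ol
Product: 21 (1S)-1-{(2S,3R)-3-(TBS-oxymethyl)-7-methoxy-5-[3-(TBS-oxy)propyl]-2,3-dihydro-1-benzofuran-2-yl}cyclohex-3-en-1-ol
Conditions: second-generation Grubbs catalyst RuCl2(=CHPh)(H2IMes)(PCy3) (3 mol %), CH2Cl2 (0.005 M), 40 °C
Reagents that add atoms: none
Why: The ruthenium benzylidene undergoes [2+2] cycloaddition and cycloreversion with one terminal alkene of 20 to put a ruthenium alkylidene on that arm, which adds to the second terminal alkene and collapses through a ruthenacyclobutane to the ring alkene and Ru=CH2, the chain carrier, with ethene lost as gas. The closest known reaction type is ring-closing olefin metathesis of a 1,7-diene to a cyclohexene. The one ring closed is the six-membered carbocycle C1'–C6', closed by forming the C3'=C4' double bond between the allyl arm (C2', C3') and the but-3-enyl arm (C6', C5', C4') that share C1'; the cis ring alkene is the only possible geometry. No stereocentre is created: C1', set in step 8, is untouched and becomes the control element for C3' and C4' in steps 10 and 11. The step needs ring closure to win over intermolecular metathesis, which the quaternary C1' (gem-disubstituent effect), the favourable ring size, high dilution and the absence of any other alkene in 20 secure; the free tertiary hydroxyl, the aryl ethers and the silyl ethers are inert to the catalyst.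

Step 10
Reactants: 21 (1S)-cyclohex-3-en-1-ol
Product: 22 (1S,3S,6R)-3-{(2S,3R)-3-(TBS-oxymethyl)-7-methoxy-5-[3-(TBS-oxy)propyl]-2,3-dihydro-1-benzofuran-2-yl}-7-oxabicyclo[4.1.0]heptan-3-ol (epoxide oxygen syn to the hydroxyl; 1'S,3'S,4'R)
Conditions: VO(acac)2 (5 mol %), t-BuOOH (decane), CH2Cl2, 0 °C → rt
Reagents that add atoms: tert-butyl hydroperoxide, CC(C)(C)OO
Why: Vanadium-catalysed hydroxyl-directed epoxidation of a homoallylic alcohol, in which the C1' hydroxyl, axial because the large dihydrobenzofuranyl group sits equatorial, binds the vanadium alkylperoxide and delivers oxygen to the face of C3'=C4' syn to itself, setting C3' and C4' as (3'S,4'R).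

Step 11
Reactants: 22 syn-epoxy alcohol
Product: 24 target, via bis-silyl methoxy diol 23 (not isolated)
Conditions: CSA, MeOH, 0 °C → rt
Reagents that add atoms: methanol, CO
Why: Acid-catalysed epoxide methanolysis under Fürst–Plattner (trans-diaxial) control, in which methanol attacks C4' anti to the epoxide oxygen in the half-chair that keeps the dihydrobenzofuranyl group equatorial (C3' is also deactivated by the nearer C1' oxygen), giving C4'–OMe and C3'–OH trans-diaxial with C3'–OH cis to C1'–OH, (3'S,4'S), after which the same acid removes both primary silyl ethers by methanolysis.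

Compound list
1 | dihydroconiferyl alcohol, 4-(3-hydroxypropyl)-2-methoxyphenol | COc1cc(CCCO)ccc1O | starting material
2 | 2-bromo-4-(3-hydroxypropyl)-6-methoxyphenol | COc1cc(CCCO)cc(Br)c1O | intermediate
3 | 1-bromo-2-(TBS-oxy)-3-methoxy-5-[3-(TBS-oxy)propyl]benzene | COc1cc(CCCO[Si](C)(C)C(C)(C)C)cc(Br)c1O[Si](C)(C)C(C)(C)C | intermediate
4 | aryllithium from 3 (not isolated) | COc1cc(CCCO[Si](C)(C)C(C)(C)C)cc([Li])c1O[Si](C)(C)C(C)(C)C | intermediate
5 | lithium aryltriisopropoxyborate (not isolated) | COc1cc(CCCO[Si](C)(C)C(C)(C)C)cc([B-](OC(C)C)(OC(C)C)OC(C)C)c1O[Si](C)(C)C(C)(C)C.[Li+] | intermediate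
6 | {2-(TBS-oxy)-3-methoxy-5-[3-(TBS-oxy)propyl]phenyl}boronic acid | COc1cc(CCCO[Si](C)(C)C(C)(C)C)cc(B(O)O)c1O[Si](C)(C)C(C)(C)C | intermediate
7 | furan-2(5H)-one | O=C1OCC=C1 | starting material
8 | (4R)-4-{2-(TBS-oxy)-3-methoxy-5-[3-(TBS-oxy)propyl]phenyl}oxolan-2-one | O=C1C[C@H](c2cc(CCCO[Si](C)(C)C(C)(C)C)cc(OC)c2O[Si](C)(C)C(C)(C)C)CO1 | intermediate
9 | lithium enolate of 8 (not isolated) | [Li+].[O-]C1=C[C@H](c2cc(CCCO[Si](C)(C)C(C)(C)C)cc(OC)c2O[Si](C)(C)C(C)(C)C)CO1 | intermediate
10 | (3S,4R)-3-iodo-4-{2-(TBS-oxy)-3-methoxy-5-[3-(TBS-oxy)propyl]phenyl}oxolan-2-one, iodine trans to aryl (not isolated) | O=C1OC[C@@H](c2cc(CCCO[Si](C)(C)C(C)(C)C)cc(OC)c2O[Si](C)(C)C(C)(C)C)[C@@H]1I | intermediate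
11 | tetrabutylammonium phenoxide of the (3S,4R)-iodolactone, aryl silyl ether removed (not isolated) | O=C1OC[C@@H](c2cc(CCCO[Si](C)(C)C(C)(C)C)cc(OC)c2[O-])[C@@H]1I.CCCC[N+](CCCC)(CCCC)CCCC | intermediate
12 | cis-fused tricyclic lactone, (3aR,8bR)-5-methoxy-7-[3-(TBS-oxy)propyl]-3a,8b-dihydro-1H-furo[3,4-b][1]benzofuran-3-one; (2R,3R) in dihydrobenzofuran numbering | COc1cc(CCCO[Si](C)(C)C(C)(C)C)cc2c1O[C@@H](C(=O)O3)[C@H]2C3 | intermediate
13 | but-3-enylmagnesium bromide | C=CCC[Mg]Br | starting material
14 | bromomagnesium hemiketalate of 15 (not isolated) | COc1cc(CCCO[Si](C)(C)C(C)(C)C)cc2c1O[C@@H](C(O[Mg]Br)(CCC=C)O3)[C@H]2C3 | intermediate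
15 | cis-fused lactol, cyclic hemiketal of the (2R,3R)-3-(hydroxymethyl)-2-(pent-4-enoyl)dihydrobenzofuran, both hemiketal epimers | COc1cc(CCCO[Si](C)(C)C(C)(C)C)cc2c1O[C@@H](C(O)(CCC=C)O3)[C@H]2C3 | intermediate
16 | cis ketone, 1-{(2R,3R)-3-(TBS-oxymethyl)-7-methoxy-5-[3-(TBS-oxy)propyl]-2,3-dihydro-1-benzofuran-2-yl}pent-4-en-1-one (not isolated) | COc1cc(CCCO[Si](C)(C)C(C)(C)C)cc2c1O[C@@H](C(=O)CCC=C)[C@H]2CO[Si](C)(C)C(C)(C)C | intermediate
17 | trans ketone, 1-{(2S,3R)-3-(TBS-oxymethyl)-7-methoxy-5-[3-(TBS-oxy)propyl]-2,3-dihydro-1-benzofuran-2-yl}pent-4-en-1-one | COc1cc(CCCO[Si](C)(C)C(C)(C)C)cc2c1O[C@H](C(=O)CCC=C)[C@H]2CO[Si](C)(C)C(C)(C)C | intermediate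
18 | allylmagnesium bromide | C=CC[Mg]Br | starting material
19 | bromomagnesium alkoxide of 20 (not isolated) | COc1cc(CCCO[Si](C)(C)C(C)(C)C)cc2c1O[C@H]([C@](CC=C)(O[Mg]Br)CCC=C)[C@H]2CO[Si](C)(C)C(C)(C)C | intermediate
20 | (4S)-4-{(2S,3R)-3-(TBS-oxymethyl)-7-methoxy-5-[3-(TBS-oxy)propyl]-2,3-dihydro-1-benzofuran-2-yl}octa-1,7-dien-4-ol | COc1cc(CCCO[Si](C)(C)C(C)(C)C)cc2c1O[C@H]([C@](CC=C)(O)CCC=C)[C@H]2CO[Si](C)(C)C(C)(C)C | intermediate
21 | (1S)-1-{(2S,3R)-3-(TBS-oxymethyl)-7-methoxy-5-[3-(TBS-oxy)propyl]-2,3-dihydro-1-benzofuran-2-yl}cyclohex-3-en-1-ol | COc1cc(CCCO[Si](C)(C)C(C)(C)C)cc2c1O[C@H]([C@]1(O)CCC=CC1)[C@H]2CO[Si](C)(C)C(C)(C)C | intermediate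
22 | (1S,3S,6R)-3-{(2S,3R)-3-(TBS-oxymethyl)-7-methoxy-5-[3-(TBS-oxy)propyl]-2,3-dihydro-1-benzofuran-2-yl}-7-oxabicyclo[4.1.0]heptan-3-ol, epoxide syn to OH | COc1cc(CCCO[Si](C)(C)C(C)(C)C)cc2c1O[C@H]([C@]1(O)CC[C@H]3O[C@H]3C1)[C@H]2CO[Si](C)(C)C(C)(C)C | intermediate
23 | (1S,3S,4S)-1-{(2S,3R)-3-(TBS-oxymethyl)-7-methoxy-5-[3-(TBS-oxy)propyl]-2,3-dihydro-1-benzofuran-2-yl}-4-methoxycyclohexane-1,3-diol (not isolated) | COc1cc(CCCO[Si](C)(C)C(C)(C)C)cc2c1O[C@H]([C@]1(O)CC[C@H](OC)[C@@H](O)C1)[C@H]2CO[Si](C)(C)C(C)(C)C | intermediate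
24 | (1S,3S,4S)-1-[(2S,3R)-3-(hydroxymethyl)-5-(3-hydroxypropyl)-7-methoxy-2,3-dihydro-1-benzofuran-2-yl]-4-methoxycyclohexane-1,3-diol | COc1cc(CCCO)cc2c1O[C@H]([C@]1(O)CC[C@H](OC)[C@@H](O)C1)[C@H]2CO | target

Total step count: 11. Longest linear sequence: 11 steps (from 1).

Steps most likely to fail

Step 8. The facial selectivity of the allyl addition may be poor if the weakly basic aryl ether oxygen holds magnesium too loosely, so that the open Felkin-type pathway competes and the C1' epimer forms. The fallback sets out from ketone 17 and comes back at carbinol 20. It takes the facial choice away from the substrate chelate and gives it to a chiral reagent: allylboration of the ketone with a B-allyl-10-phenyl-9-borabicyclo[3.3.2]decane of the enantiomer matched to the (4S) product, Et2O, −78 °C, followed by oxidative work-up (NaOH, H2O2). No new compound arises on the way.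

Step 5. The iodolactone may lose hydrogen iodide or be reduced back to the lactone before the phenoxide closes the ring, and fluoride may also strip the alkyl silyl ether. The fallback sets out from lactone 8 and comes back at tricyclic lactone 12, closing the oxygen ring by a Mitsunobu etherification instead of a halide displacement. Hydroxylation of the potassium enolate of 8 with 2-(phenylsulfonyl)-3-phenyloxaziridine (KN(SiMe3)2, THF, −78 °C) anti to the aryl group should give the trans α-hydroxy lactone F1. KHF2 in MeOH should remove only the aryl silyl ether to give the hydroxy phenol F2. PPh3 and DIAD in THF should then join the phenol oxygen to the carbinol carbon with inversion, which gives the cis-fused 12.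

Step 4. Transmetalation of the hindered ortho-silyloxy boronic acid may be slow, so that protodeboronation in the aqueous medium and hydrolysis of the butenolide overtake the conjugate addition. The fallback sets out from boronic acid 6 and comes back at lactone 8, making the C–C bond and the stereocentre in separate events. Suzuki–Miyaura coupling of 6 with 4-bromofuran-2(5H)-one (Pd(PPh3)4, KF, THF, 60 °C) should give the 4-arylbutenolide F3. Copper hydride asymmetric conjugate reduction (Cu(OAc)2·H2O, the p-tol-BINAP enantiomer that delivers hydride to the face giving the 4R product, polymethylhydrosiloxane, t-BuOH, toluene) should then give 8.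

Further compounds
F0 | step 8 | none | none
F1 | step 5 | (3S,4R)-3-hydroxy-4-{2-(TBS-oxy)-3-methoxy-5-[3-(TBS-oxy)propyl]phenyl}oxolan-2-one | O=C1OC[C@@H](c2cc(CCCO[Si](C)(C)C(C)(C)C)cc(OC)c2O[Si](C)(C)C(C)(C)C)[C@@H]1O
F2 | step 5 | (3S,4R)-3-hydroxy-4-{2-hydroxy-3-methoxy-5-[3-(TBS-oxy)propyl]phenyl}oxolan-2-one | O=C1OC[C@@H](c2cc(CCCO[Si](C)(C)C(C)(C)C)cc(OC)c2O)[C@@H]1O
F3 | step 4 | 4-{2-(TBS-oxy)-3-methoxy-5-[3-(TBS-oxy)propyl]phenyl}furan-2(5H)-one | O=C1C=C(c2cc(CCCO[Si](C)(C)C(C)(C)C)cc(OC)c2O[Si](C)(C)C(C)(C)C)CO1
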